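**Strategy.** The plan cuts the dihydrofuran ring of the benzofuran unit (O1, C2, C3, C3a, C7a) at O1–C2 and C2–C3, so that C2 and its aryl group arrive last as a one-carbon unit. The key step is a (4+1) annulation. The ortho-hydroxybenzhydryl motif formed by the phenol oxygen O1, C7a, C3a and the benzylic C3 (a member of the eight-membered ring) is unmasked as an ortho-quinone methide, which takes up a 4-methoxybenzyl sulfonium ylide. Two bonds, the ring and the trans C2/C3 stereocentres form in one operation. The precursor is the complete indane-fused dibenzocyclooctene core, assembled by a Staunton–Weinreb annulation and a two-carbon aryne ring expansion.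

Key step: step 15

Labels used below: C-f = C2 and C-d = C3 of the dihydrobenzofuran; C-c = the eight-ring CH carrying a 4-oxyphenyl group; C-b and C-e = the two ring-fusion CH atoms (C-b bonded to C-c, C-e bonded to C-a); C-a = the indane CH carrying a 4-oxyphenyl group; ring B = oxygenated ring of the indane, ring C = oxygenated ring between C-c and C-d, ring D = benzene ring of the benzofuran. In the target: C-a R, C-b R, C-c R, C-d R, C-e S, C-f R.

Assumption: 1, 2 (as a 0.5 M solution in THF) and 4 are taken as purchasable. In step 8 the amine enantiomer that gives the less soluble salt with the wanted acid is meant.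

**Step 1**
Reactants: 1 methyl 2-bromo-3,5-dimethoxybenzoate; 2 (4-methoxybenzyl)zinc chloride
Product: 3 methyl 3,5-dimethoxy-2-(4-methoxybenzyl)benzoate
Conditions: Pd(OAc)2 (2 mol%), SPhos (4 mol%), THF, 50 °C
Reagents that add atoms: none
Why: Negishi cross-coupling, in which the SPhos-ligated palladium catalyst should insert into the hindered C–Br bond and couple the benzylic zinc reagent without touching the ester; no stereocentre is formed.

**Step 2**
Reactants: 3 methyl 3,5-dimethoxy-2-(4-methoxybenzyl)benzoate; 4 methyl (E)-3-(3,5-dimethoxyphenyl)acrylate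
Product: 5 methyl 3-(3,5-dimethoxyphenyl)-5,7-dimethoxy-4-(4-methoxyphenyl)-1-oxotetralin-2-carboxylate (racemic; 2,3-trans and 3,4-trans; C4 = C-c, C3 = C-b, C2 = C-e, C1 = C-d)
Conditions: LiN(i-Pr)2 (1.2 equiv), THF, −78 °C; then 4, −78 to 0 °C; AcOH quench
Reagents that add atoms: none
Why: Staunton–Weinreb annulation (Michael addition then Dieckmann condensation), in which the laterally lithiated dienolate of 3 should add through C-c to the β-carbon of 4 and the ester enolate then closes onto the benzoate carbonyl; C-c and C-b are set together in a lithium-bridged endo-type transition state with the C-c aryl group turned outward, which should place the two aryl groups trans (also the diaxial arrangement that avoids the peri-methoxy group and the C2 ester), while C-e stays labile (keto–enol).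

**Step 3**
Reactants: 6 3,5-dimethoxyphenol
Product: 7 3,5-dimethoxyphenyl N-isopropylcarbamate
Conditions: i-PrNCO, Et3N (cat.), CH2Cl2, rt
Reagents that add atoms: isopropyl isocyanate, CC(C)N=C=O
Why: Base-catalysed addition of the phenol to the isocyanate should give the carbamate that directs the ortho-metalation of step 4.

**Step 4**
Reactants: 7 3,5-dimethoxyphenyl N-isopropylcarbamate
Product: 10 3,5-dimethoxy-2-(trimethylsilyl)phenyl N-isopropylcarbamate, via N-silyl carbamate 8 (not isolated), via N-silyl C-silyl carbamate 9 (not isolated)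
Conditions: TBSOTf, TMEDA, Et2O, 0 °C to rt; n-BuLi, TMEDA, −78 °C; TMSCl, −78 °C to rt; aqueous NaHSO4 work-up
Reagents that add atoms: chlorotrimethylsilane, C[Si](C)(C)Cl; tert-butyldimethylsilyl triflate (its atoms stay only in 8 and 9), CC(C)(C)[Si](C)(C)OS(=O)(=O)C(F)(F)F
Why: Directed ortho-metalation, in which the transiently N-silylated carbamate should direct lithiation to C2 (flanked by the carbamate and a methoxy group), TMSCl quenches the aryllithium, and the work-up removes the N-silyl group.

**Step 5**
Reactants: 10 3,5-dimethoxy-2-(trimethylsilyl)phenyl N-isopropylcarbamate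
Product: 12 3,5-dimethoxy-2-(trimethylsilyl)phenyl trifluoromethanesulfonate, via silyl phenol 11 (not isolated)
Conditions: DBU, Et2NH, MeCN, 40 °C; then PhNTf2, rt
Reagents that add atoms: N-phenylbis(trifluoromethanesulfonimide), O=S(=O)(N(c1ccccc1)S(=O)(=O)C(F)(F)F)C(F)(F)F
Why: E1cB cleavage of the carbamate by DBU (the isocyanate is scavenged by diethylamine) should free the phenol, which is triflated in the same pot to the ortho-silylaryl triflate.

**Step 6**
Reactants: 5 racemic tetralone ketoester; 12 3,5-dimethoxy-2-(trimethylsilyl)phenyl trifluoromethanesulfonate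
Product: 14 methyl 6-(3,5-dimethoxyphenyl)-2,4,9,11-tetramethoxy-5-(4-methoxyphenyl)-12-oxo-5,6,7,12-tetrahydrodibenzo[a,d][8]annulene-7-carboxylate (racemic; 5,6-trans and 6,7-trans; C5 = C-c, C6 = C-b, C7 = C-e, C12 = C-d), via 3,5-dimethoxybenzyne 13 (not isolated)
Conditions: CsF (2.5 equiv), MeCN, 80 °C
Reagents that add atoms: none
Why: Aryne acyl-alkylation (formal insertion of an aryne into the C–C bond of a β-ketoester), in which the enolate carbon C-e should add to the aryne carbon remote from the flanking methoxy group, the aryl anion ortho to that methoxy group attacks the C-d ketone, and fragmentation of the benzocyclobutenoxide expands the six-membered ring to the eight-membered aryl ketone carrying ring D; C-b and C-c are untouched and C-e (α to the ester) is reprotonated to the more stable epimer.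

**Step 7**
Reactants: 14 racemic eight-ring keto ester
Product: 15 6-(3,5-dimethoxyphenyl)-2,4,9,11-tetramethoxy-5-(4-methoxyphenyl)-12-oxo-5,6,7,12-tetrahydrodibenzo[a,d][8]annulene-7-carboxylic acid (racemic)
Conditions: LiOH, THF/MeOH/H2O, 50 °C; then 1 M HCl
Reagents that add atoms: lithium hydroxide, [Li+].[OH-]
Why: Saponification of the methyl ester, with the diaryl ketone inert and the epimerisable C-e left at its thermodynamic configuration.

**Step 8**
Reactants: 15 racemic eight-ring keto acid
Product: 16 the single enantiomer of acid 15 with C-b, C-c and C-e arranged as in the target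
Conditions: 1-phenylethylamine (1 equiv, enantiomer chosen to crystallise with 16), EtOAc/EtOH, fractional crystallisation of the salt; then 1 M HCl, EtOAc
Reagents that add atoms: none
Why: Classical resolution through diastereomeric ammonium salts should fix the absolute configuration at C-b and C-c (assignment to be confirmed by X-ray analysis of the salt); no stereocentre is formed.

**Step 9**
Reactants: 16 enantiopure eight-ring keto acid
Product: 17 pentacyclic diketone (5,7-dimethoxyindan-1-one with carbonyl C-a, trans-fused through C-e/C-b to the dibenzocyclooctenone with carbonyl C-d)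
Conditions: (CF3CO)2O, CH2Cl2, 0 °C to rt
Reagents that add atoms: none
Why: Intramolecular Friedel–Crafts acylation through the mixed anhydride, in which only the ortho carbon of the C-b aryl group (ring B, activated ortho/para by its methoxy groups) is in reach; C-e, now α to the new ketone, should equilibrate to the trans ring fusion (ring D trans to C-c).

**Step 10**
Reactants: 17 pentacyclic diketone; 18 4-bromoanisole
Product: 19 tertiary alcohol at C-a (4-methoxyphenyl added to the indanone carbonyl anti to ring D; C-d ketone intact)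
Conditions: 18, n-BuLi, THF, −78 °C; anhydrous CeCl3, −78 °C; then 17, −78 to −40 °C; aqueous NH4Cl
Reagents that add atoms: none
Why: 1,2-Addition of an organocerium reagent, which is weakly basic and should add to the enolisable indanone carbonyl C-a while the tri-ortho-substituted diaryl ketone C-d is too hindered to react; the carbinol configuration is of no consequence.

**Step 11**
Reactants: 19 tertiary alcohol at C-a
Product: 20 hepta-O-methyl ketone (C-a–H; the C-a aryl group cis to ring D; C-a, C-b, C-c and C-e as in the target; C-d a diaryl ketone)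
Conditions: Et3SiH (5 equiv), CF3CO2H, CH2Cl2, −40 to 0 °C
Reagents that add atoms: none
Why: Ionic hydrogenation, in which the acid ionises the tertiary dibenzylic alcohol and the silane should deliver hydride to C-a from the face opposite the adjacent ring D, placing the C-a aryl group cis to ring D.

**Step 12**
Reactants: 20 hepta-O-methyl ketone
Product: 21 ortho-hydroxy ketone (20 with the ring D methoxy group ortho to the C-d carbonyl cleaved to OH)
Conditions: BCl3 (1.5 equiv), CH2Cl2, −78 to 0 °C; aqueous work-up
Reagents that add atoms: none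
Why: Chelation-controlled demethylation, in which BCl3 bound to the C-d carbonyl should cleave only the methoxy group ortho to it and so uncover the phenol oxygen of the future furan ring.

**Step 13**
Reactants: 21 ortho-hydroxy ketone
Product: 23 sulfone (C-d bearing H and p-tolylsulfonyl; both C-d epimers), via benzhydrol 22 (not isolated)
Conditions: NaBH4, THF/MeOH, 0 to 40 °C; neutral work-up; then p-TolSO2H, CH2Cl2, rt
Reagents that add atoms: p-toluenesulfinic acid, Cc1ccc(S(=O)O)cc1
Why: Hydride reduction to the ortho-hydroxybenzhydrol, then SN1 exchange of hydroxyl for sulfinate through the stabilised benzhydryl cation, should give a base-labile precursor of the ortho-quinone methide; the configuration at C-d is irrelevant.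

**Step 14**
Reactants: 24 4-methoxybenzyl alcohol
Product: 25 1-(4-methoxybenzyl)tetrahydrothiophenium tetrafluoroborate
Conditions: tetrahydrothiophene, HBF4 (48% aq.), rt; precipitation with Et2O
Reagents that add atoms: tetrahydrothiophene, C1CCSC1; tetrafluoroboric acid, [H+].F[B-](F)(F)F
Why: Acid-promoted SN1 alkylation of the sulfide by the 4-methoxybenzyl cation should give the crystalline sulfonium salt.

**Step 15**
Reactants: 23 sulfone; 25 1-(4-methoxybenzyl)tetrahydrothiophenium tetrafluoroborate
Product: 27 octa-O-methyl derivative of the target, via ortho-quinone methide 26 (not isolated)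
Conditions: Cs2CO3 (3 equiv), 25 (1.5 equiv), CH2Cl2, 0 °C to rt
Reagents that add atoms: none
Why: Cs2CO3 should eliminate p-toluenesulfinate from the phenol 23 to give the ortho-quinone methide 26 and deprotonate 25 to its ylide; the ylide carbon adds to C-d (1,4-addition) and the resulting phenoxide displaces tetrahydrothiophene at C-f. This is the known (4+1) annulation of ortho-quinone methides with sulfur ylides to trans-2,3-dihydrobenzofurans. The furan ring closes by 5-exo-tet O-alkylation (SN2 at C-f) after the intermolecular C–C bond formation. C-d is set by the substrate: the ylide should approach the face of the eight-membered ring that carries the hydrogens at C-c and C-e, away from the aryl group on C-c and the indane carbon C-a on C-e. C-f is set relative to C-d by the anti betaine and inversion in the ring closure, and the trans isomer is also the thermodynamic one. The step needs C-alkylation at C-d to outrun O-benzylation of the phenoxide by 25, which the fast conjugate addition of the semi-stabilised ylide to the quinone methide should secure.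

**Step 16**
Reactants: 27 octa-O-methyl derivative of the target
Product: 28 target
Conditions: BBr3 (20 equiv), CH2Cl2, −78 °C to rt; MeOH then H2O
Reagents that add atoms: none
Why: Exhaustive cleavage of the eight aryl methyl ethers with BBr3, in which any reversible opening at C-f should return the thermodynamically preferred trans-dihydrobenzofuran.

**Compound list**

1 | methyl 2-bromo-3,5-dimethoxybenzoate | COC(=O)c1cc(OC)cc(OC)c1Br | starting material
2 | (4-methoxybenzyl)zinc chloride | COc1ccc(C[Zn]Cl)cc1 | starting material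
3 | methyl 3,5-dimethoxy-2-(4-methoxybenzyl)benzoate | COC(=O)c1cc(OC)cc(OC)c1Cc1ccc(OC)cc1 | intermediate
4 | methyl (E)-3-(3,5-dimethoxyphenyl)acrylate | COC(=O)/C=C/c1cc(OC)cc(OC)c1 | starting material
5 | methyl 3-(3,5-dimethoxyphenyl)-5,7-dimethoxy-4-(4-methoxyphenyl)-1-oxotetralin-2-carboxylate (racemic; 2,3-trans, 3,4-trans; enantiomer carried on is drawn) | COC(=O)[C@H]1C(=O)c2cc(OC)cc(OC)c2[C@@H](c2ccc(OC)cc2)[C@@H]1c1cc(OC)cc(OC)c1 | intermediate
6 | 3,5-dimethoxyphenol | COc1cc(O)cc(OC)c1 | starting material
7 | 3,5-dimethoxyphenyl N-isopropylcarbamate | COc1cc(OC)cc(OC(=O)NC(C)C)c1 | intermediate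
8 | 3,5-dimethoxyphenyl N-(tert-butyldimethylsilyl)-N-isopropylcarbamate | COc1cc(OC)cc(OC(=O)N(C(C)C)[Si](C)(C)C(C)(C)C)c1 | intermediate
9 | 3,5-dimethoxy-2-(trimethylsilyl)phenyl N-(tert-butyldimethylsilyl)-N-isopropylcarbamate | COc1cc(OC)c([Si](C)(C)C)c(OC(=O)N(C(C)C)[Si](C)(C)C(C)(C)C)c1 | intermediate
10 | 3,5-dimethoxy-2-(trimethylsilyl)phenyl N-isopropylcarbamate | COc1cc(OC)c([Si](C)(C)C)c(OC(=O)NC(C)C)c1 | intermediate
11 | 3,5-dimethoxy-2-(trimethylsilyl)phenol | COc1cc(OC)c([Si](C)(C)C)c(O)c1 | intermediate
12 | 3,5-dimethoxy-2-(trimethylsilyl)phenyl trifluoromethanesulfonate | COc1cc(OC)c([Si](C)(C)C)c(OS(=O)(=O)C(F)(F)F)c1 | intermediate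
13 | 3,5-dimethoxybenzyne | COC1=CC(OC)=CC#C1 | intermediate
14 | methyl 6-(3,5-dimethoxyphenyl)-2,4,9,11-tetramethoxy-5-(4-methoxyphenyl)-12-oxo-5,6,7,12-tetrahydrodibenzo[a,d][8]annulene-7-carboxylate (racemic; 5,6-trans, 6,7-trans; enantiomer carried on is drawn) | COC(=O)[C@H]1c2cc(OC)cc(OC)c2C(=O)c2cc(OC)cc(OC)c2[C@@H](c2ccc(OC)cc2)[C@@H]1c1cc(OC)cc(OC)c1 | intermediate
15 | the 7-carboxylic acid of 14 (racemic; enantiomer carried on is drawn) | OC(=O)[C@H]1c2cc(OC)cc(OC)c2C(=O)c2cc(OC)cc(OC)c2[C@@H](c2ccc(OC)cc2)[C@@H]1c1cc(OC)cc(OC)c1 | intermediate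
16 | acid 15 as the single enantiomer (C-b, C-c, C-e as in the target) | OC(=O)[C@H]1c2cc(OC)cc(OC)c2C(=O)c2cc(OC)cc(OC)c2[C@@H](c2ccc(OC)cc2)[C@@H]1c1cc(OC)cc(OC)c1 | intermediate
17 | pentacyclic diketone (indanone carbonyl C-a, diaryl ketone C-d, trans ring fusion C-b/C-e) | O=C1c2c(OC)cc(OC)cc2[C@H]2[C@H](c3ccc(OC)cc3)c3c(OC)cc(OC)cc3C(=O)c3c(OC)cc(OC)cc3[C@H]12 | intermediate
18 | 4-bromoanisole | COc1ccc(Br)cc1 | starting material
19 | tertiary alcohol at C-a (aryl anti to ring D) | COc1ccc([C@@]2(O)c3c(OC)cc(OC)cc3[C@H]3[C@H](c4ccc(OC)cc4)c4c(OC)cc(OC)cc4C(=O)c4c(OC)cc(OC)cc4[C@H]23)cc1 | intermediate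
20 | hepta-O-methyl ketone (C-a aryl cis to ring D; C-d carbonyl) | COc1ccc([C@@H]2c3c(OC)cc(OC)cc3[C@H]3[C@H](c4ccc(OC)cc4)c4c(OC)cc(OC)cc4C(=O)c4c(OC)cc(OC)cc4[C@H]23)cc1 | intermediate
21 | ortho-hydroxy ketone (ring D phenol ortho to C-d carbonyl) | COc1ccc([C@@H]2c3c(OC)cc(OC)cc3[C@H]3[C@H](c4ccc(OC)cc4)c4c(OC)cc(OC)cc4C(=O)c4c(O)cc(OC)cc4[C@H]23)cc1 | intermediate
22 | ortho-hydroxybenzhydrol (C-d–OH, both epimers) | COc1ccc([C@@H]2c3c(OC)cc(OC)cc3[C@H]3[C@H](c4ccc(OC)cc4)c4c(OC)cc(OC)cc4C(O)c4c(O)cc(OC)cc4[C@H]23)cc1 | intermediate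
23 | sulfone (C-d–SO2-p-tolyl, both epimers) | COc1ccc([C@@H]2c3c(OC)cc(OC)cc3[C@H]3[C@H](c4ccc(OC)cc4)c4c(OC)cc(OC)cc4C(S(=O)(=O)c4ccc(C)cc4)c4c(O)cc(OC)cc4[C@H]23)cc1 | intermediate
24 | 4-methoxybenzyl alcohol | COc1ccc(CO)cc1 | starting material
25 | 1-(4-methoxybenzyl)tetrahydrothiophenium tetrafluoroborate | COc1ccc(C[S+]2CCCC2)cc1.F[B-](F)(F)F | intermediate
26 | ortho-quinone methide (ring D as a cyclohexadienone, exocyclic C-d=C bond inside the eight-membered ring) | COc1ccc([C@@H]2c3c(OC)cc(OC)cc3[C@H]3[C@H](c4ccc(OC)cc4)c4c(OC)cc(OC)cc4/C=C4/C(=O)C=C(OC)C=C4[C@H]23)cc1 | intermediate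
27 | octa-O-methyl derivative of the target | COc1ccc([C@@H]2c3c(OC)cc(OC)cc3[C@H]3[C@H](c4ccc(OC)cc4)c4c(OC)cc(OC)cc4[C@@H]4c5c(cc(OC)cc5[C@H]23)O[C@H]4c2ccc(OC)cc2)cc1 | intermediate
28 | target | Oc1ccc([C@@H]2c3c(O)cc(O)cc3[C@H]3[C@H](c4ccc(O)cc4)c4c(O)cc(O)cc4[C@@H]4c5c(cc(O)cc5[C@H]23)O[C@H]4c2ccc(O)cc2)cc1 | target

**Step count.** Total: 16 steps. Longest linear sequence: 13 steps (6 → 7 → 10 → 12 → 14 → 15 → 16 → 17 → 19 → 20 → 21 → 23 → 27 → 28).

**Steps most likely to fail**

Step 6 (ring expansion). The hindered, fully substituted enolate of 5 may be O-arylated, or the aryl anion may be protonated before it reaches the C-d carbonyl, so that the ketoester is arylated but the ring is not expanded. Fallback: the same reorganisation is run stepwise, setting out from 5. Arylation of 5 with (2-bromo-3,5-dimethoxyphenyl)lead triacetate F1 (made from the arylboronic acid and Pb(OAc)4; pyridine, CHCl3, 50 °C) should give the quaternary α-aryl ketoester F2. Bromine–lithium exchange (t-BuLi, THF, −100 °C) then generates the aryl anion next to the ketone, which should add, fragment and, after protonation, rejoin the route at 14.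

Step 11 (C-a). The cation may lose the C-e proton to a tetrasubstituted indene whose reprotonation would scramble C-e (cis ring fusion), or hydride may arrive syn to ring D. Fallback: setting out from 19, O-acylation (LiN(SiMe3)2, then ClC(O)CO2Me, THF, −78 °C) should give the methyl oxalate F3. Radical deoxygenation follows (Bu3SnH, AIBN, toluene, 110 °C). The planar benzylic radical cannot lose the C-e proton and should take hydrogen from the same less hindered face. The route is rejoined at 20.

Step 15 (key step). The ylide may attack the wrong face of C-d, or the phenoxide may be O-benzylated by 25 before the quinone methide forms. Fallback: setting out from 21, O-alkylation with 4-methoxybenzyl chloride (K2CO3, DMF) should give the ether F4, and condensation with hydrazine hydrate (EtOH, AcOH, 80 °C) the hydrazone F5. Oxidation with MnO2 (CH2Cl2) gives the diaryldiazomethane F6, which is treated in the same pot with Rh2(PTAD)4, used as whichever enantiomer delivers the C-d configuration of 27. The donor/donor rhodium carbene should insert into the benzylic ether C–H bond, closing the same ring through the C-d–C-f bond with catalyst-controlled face selection at C-d. Should the cis isomer F7 (C-f epimer) form, brief treatment with CF3CO2H should equilibrate it at C-f. The route is rejoined at 27.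

**Further compounds**

F1 | step 6 | (2-bromo-3,5-dimethoxyphenyl)lead triacetate | COc1cc(OC)c(Br)c([Pb](OC(C)=O)(OC(C)=O)OC(C)=O)c1
F2 | step 6 | methyl 2-(2-bromo-3,5-dimethoxyphenyl)-3-(3,5-dimethoxyphenyl)-5,7-dimethoxy-4-(4-methoxyphenyl)-1-oxotetralin-2-carboxylate (racemic) | COC(=O)[C@]1(c2cc(OC)cc(OC)c2Br)C(=O)c2cc(OC)cc(OC)c2[C@@H](c2ccc(OC)cc2)[C@@H]1c1cc(OC)cc(OC)c1
F3 | step 11 | methyl oxalate ester of the tertiary alcohol 19 | COc1ccc([C@@]2(OC(=O)C(=O)OC)c3c(OC)cc(OC)cc3[C@H]3[C@H](c4ccc(OC)cc4)c4c(OC)cc(OC)cc4C(=O)c4c(OC)cc(OC)cc4[C@H]23)cc1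
F4 | step 15 | 4-methoxybenzyl ether of phenol 21 | COc1ccc([C@@H]2c3c(OC)cc(OC)cc3[C@H]3[C@H](c4ccc(OC)cc4)c4c(OC)cc(OC)cc4C(=O)c4c(OCc5ccc(OC)cc5)cc(OC)cc4[C@H]23)cc1
F5 | step 15 | hydrazone of ketone F4 | COc1ccc([C@@H]2c3c(OC)cc(OC)cc3[C@H]3[C@H](c4ccc(OC)cc4)c4c(OC)cc(OC)cc4C(=NN)c4c(OCc5ccc(OC)cc5)cc(OC)cc4[C@H]23)cc1
F6 | step 15 | diaryldiazomethane from F5 | COc1ccc([C@@H]2c3c(OC)cc(OC)cc3[C@H]3[C@H](c4ccc(OC)cc4)c4c(OC)cc(OC)cc4C(=[N+]=[N-])c4c(OCc5ccc(OC)cc5)cc(OC)cc4[C@H]23)cc1
F7 | step 15 | C-f epimer of 27 (2,3-cis-dihydrobenzofuran) | COc1ccc([C@@H]2c3c(OC)cc(OC)cc3[C@H]3[C@H](c4ccc(OC)cc4)c4c(OC)cc(OC)cc4[C@@H]4c5c(cc(OC)cc5[C@H]23)O[C@@H]4c2ccc(OC)cc2)cc1
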